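## Structural features

The target is a germacranolide; atoms are numbered in the usual way (ring C1–C10, lactone carbons C11–C13, methyl C14 on C10, methyl C15 on C4), and these locants are used for every intermediate. A ten-membered carbocycle is fused through C6–C7 to a butenolide (O–C6, C7=C11, C12=O) whose α-carbon C11 carries C13H2OAc and whose β-carbon C7 is fully substituted. C1 and C3 are ketones on either side of C2H2 (a cyclic β-diketone), and C3 is also the carbonyl of an α,β-epoxy ketone, because C4 (quaternary, methyl C15) and C5 carry a trans-epoxide (C3 and C6 on opposite faces). C4, C5 and C6 are contiguous stereocenters (4S,5R,6R; the C5–O and C6–O bonds are erythro), C8 (R) bears the (Z)-4-acetoxy-3-methylbut-2-enoate and stands 1,3 to C6 across the sp2 carbon C7, and C10 (R) is the methyl-bearing α-carbon of the C1 ketone. The fragile groups are the acidic C2 and epimerisable C10, the two primary allylic acetates, the Z enoate, and above all the C6 proton, a vinylogous acid whose dienolate would expel the epoxide oxygen at C5 or the acetate at C13. The real difficulty is to close a ten-membered ring that contains a trans-epoxide and a tetrasubstituted butenolide, and to install a 1,3-dicarbonyl unit, without enolate chemistry near C6. The key step exploits the 1,3-relationship of the oxygens on C1 and C3: O–C1, C2 and C3(=N) are the atoms of a 4,5-dihydroisoxazole, so the C2–C3 ring bond can be made by a (3+2) cycloaddition of a C3 nitrile oxide (on quaternary C4) to a C1=C2 vinyl group on C10, which closes the carbocycle and masks the β-diketone in one operation.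

## Logic of the disconnections

43 to 40 (through 42 and 41): no carbon–carbon bond is cut. The C1 and C3 carbonyls of 43 are traced, through the C1 carbinol of 42, to the O–C1 and N=C3 bonds of the isoxazoline in 40, with the N–O bond as retron. A free β-diketone (acidic C2, enol open to O-acylation) could not be carried through the acylations, whereas the isoxazoline is inert. The gain is an end-game of two steps without base. The demand is that N–O cleavage and oxidation spare the epoxide next to C3, both allylic acetates, the enoate and the C6 proton.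

40 to 29 and 37 (through 39 and 38): the acetyl–O13 bond and the acyl–O8 bond are cut, which leaves 29 with one free hydroxyl and sets 37 apart. Acylation is placed after ring closure so that the enoate of 37 is not present as a second dipolarophile in the key step. The gain is a cycloaddition substrate without acyl groups. The demand is esterification of a hindered allylic alcohol without Z to E isomerisation of 37, and a neutral removal of the C13 ether.

29 to 26 (through 28 and 27), the key disconnection: the C2–C3 bond and the O–C1 bond are cut in a retro-(3+2) sense. This opens the ten-membered ring to an open chain that already holds C4, C5, C6, C8 and C10 and ends in an aldoxime carbon (C3) and a vinyl group (C1=C2). The gain is the loss of the medium ring and of the 1,3-dicarbonyl problem at once. The demand is that ring closure in the bridged mode outruns dimerisation of the dipole, under conditions free of strong base.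

26 to 15 and 21 (through 25, 24, 23 and 22): the C6–C7 bond and the lactone C12–O6 bond are cut. This divides the chain into two halves of similar size and lets C6 arise by addition to an aldehyde that stands next to the epoxide, so that C4, C5 and C6 all derive from one epoxidation. The demand is an alkenyl nucleophile at C7 in which C8 is cis to C13 (so that the new alkoxide is cis to the ester), and Felkin–Anh rather than chelate control in the addition.

21 to 16 (through 20, 19, 18 and 17): the two C–O bonds of the epoxide are cut back to the E alkene of 19, and the functional groups are taken back to 16. The gain is a five-carbon achiral starting material with the E geometry in place. The demand is a reagent-controlled epoxidation of a primary allylic alcohol.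

15 to 10 and 11 (through 14, 13 and 12): the enol triflate is returned to a β-keto ester and the C7–C11 bond is cut as a Claisen-type acylation. C13 is thereby brought in with C11 and C12, and the alkene geometry is reduced to the geometry of a chelated enolate. The demand is that the β-alkoxy ester enolate acylates faster than it eliminates.

10 to 4 and 5, and 4 to 1 (through 9, 8, 7, 6, 3 and 2): the C8–O bond is cut (hydroxylation of an enolate under auxiliary control), then the acyl–N bond to 5. The carboxyl carbon (C7) is traced to the trisubstituted alkene of 1, whose stereocenter becomes C10. The gain is that C10 is bought and C8 is set by a reliable auxiliary. The demand is selective cleavage of one of the two alkenes of 1.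

37 to 30 (through 36, 35, 34, 33, 32 and 31): the C3–CH3 bond and the C2–C1 (carboxyl) bond of the side-chain acid are cut. Syn-carbocupration of an ynoate fixes the Z geometry. The demand is that the (Z)-γ-hydroxy enoate never has time to lactonise.

## Other disconnections considered

Alternative 1: the C2–C3 bond is cut as an aldol bond. The forward key step would be the intramolecular aldol addition of the C2 enolate of the C1 methyl ketone in keto aldehyde A1 to its C3 aldehyde, giving the macrocyclic β-hydroxy ketone A2. This is the first plan that comes to mind for a cyclic β-diketone. It is set aside for three reasons. An enolate has to be generated in a molecule whose C6 proton is a vinylogous acid with the epoxide oxygen in the β-position. Enolisation must be steered to C2 and away from C10. A ten-membered aldol addition is reversible, whereas the cycloaddition is irreversible and needs no base. The step count is the same, since the vinyl group would first have to be oxidised to the methyl ketone.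

Alternative 2: the C7–C8 bond is cut. The isoxazoline would be made first by an intermolecular nitrile oxide cycloaddition, and the ring would be closed by a Nozaki–Hiyama–Kishi reaction of the aldehyde–triflate A3 (CrCl2, NiCl2), giving the macrocyclic allylic alcohol A4. It is set aside for these reasons. C8 would be formed in the ring closure without a controlling element and would have to be corrected by oxidation and reduction on the macrocycle. The β-triflyloxy butenolide of A3 is an addition–elimination acceptor and would have to survive hydroxylamine and the generation of the nitrile oxide. The alkenylchromium at C7 is anti-periplanar to the lactone C6–O bond and may fragment by β-elimination. The route would also be about two steps longer.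

Alternative 3: the C1–C2 bond is made in a ring expansion, with a transannular C1–C6 bond in the precursor. The forward key step would be an aldol/retro-Claisen acyl transfer in cyclohexanone A5: the C2 enolate of its methyl ketone adds to the ring ketone C1, and the C1–C6 bond then breaks with C6 leaving as the γ-carbanion of the butenolide. This would expand the six-membered ring by four carbons to the ten-membered diketone A6. It is set aside on structural grounds. The transient six-membered aldolate contains C3–C4=C5–C6, so only the Z enone can take part, and A6 has the wrong alkene geometry for the trans-epoxide. The C6 carbanion would expel the oxygen substituent on C13 (and any on C5). The configuration at C6 would be left to an uncontrolled protonation.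

Key step: step 18

Remark on the chemistry: the configuration at C1 of 29 and 38–42 is of no consequence (C1 ends as a carbonyl carbon) and is left undefined; 13 is a mixture of C11 epimers and 26 of oxime isomers, which converge; metal enolates, the acetylide and the alkenylcuprate that persist between two reagent additions are numbered, whereas species of catalytic cycles are described in the Why lines only. TBS = tert-butyldimethylsilyl, PMB = 4-methoxybenzyl.

## Steps

Step 1
Reactants: 1 (R)-β-citronellene [(3R)-3,7-dimethylocta-1,6-diene]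
Product: 3 (4R)-4-methylhex-5-enal, via ozonide 2 (not isolated)
Conditions: O3 (1 equiv), CH2Cl2, −78 °C; then Me2S, −78 °C → rt
Reagents that add atoms: ozone [O-][O+]=O
Why: Ozonolysis with reductive work-up; the trisubstituted alkene is more electron-rich than the vinyl group and should be cleaved selectively with one equivalent of ozone, and the stereocenter (later C10) is not touched.

Step 2
Reactants: 3 (4R)-4-methylhex-5-enal
Product: 4 (4R)-4-methylhex-5-enoic acid
Conditions: NaClO2, NaH2PO4, 2-methylbut-2-ene, t-BuOH/H2O, 0 °C → rt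
Reagents that add atoms: sodium chlorite [Na+].[O-]Cl=O
Why: Pinnick oxidation; the hypochlorite formed is scavenged by 2-methylbut-2-ene, so the vinyl group should survive.

Step 3
Reactants: 4 (4R)-4-methylhex-5-enoic acid; 5 (4R)-4-benzyloxazolidin-2-one
Product: 6 (4R)-4-benzyl-3-[(4R)-4-methylhex-5-enoyl]oxazolidin-2-one
Conditions: DCC, DMAP (cat.), CH2Cl2, 0 °C → rt
Reagents that add atoms: none
Why: Carbodiimide-mediated N-acylation (Steglich-type activation) attaches the oxazolidinone auxiliary.

Step 4
Reactants: 6 (4R)-4-benzyl-3-[(4R)-4-methylhex-5-enoyl]oxazolidin-2-one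
Product: 8 (4R)-4-benzyl-3-[(2R,4R)-2-hydroxy-4-methylhex-5-enoyl]oxazolidin-2-one, via sodium enolate 7 (not isolated)
Conditions: NaHMDS, THF, −78 °C; then 2-(phenylsulfonyl)-3-phenyloxaziridine, −78 °C; AcOH
Reagents that add atoms: 2-(phenylsulfonyl)-3-phenyloxaziridine O=S(=O)(c1ccccc1)N1OC1c1ccccc1
Why: Auxiliary-controlled enolate hydroxylation; the chelated (Z)-sodium enolate is oxidised by the N-sulfonyloxaziridine on the face opposite the benzyl group, which should set C8 as R.

Step 5
Reactants: 8 (4R)-4-benzyl-3-[(2R,4R)-2-hydroxy-4-methylhex-5-enoyl]oxazolidin-2-one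
Product: 9 (4R)-4-benzyl-3-[(2R,4R)-2-(TBS-oxy)-4-methylhex-5-enoyl]oxazolidin-2-one
Conditions: TBSOTf, 2,6-lutidine, CH2Cl2, −78 → 0 °C
Reagents that add atoms: tert-butyldimethylsilyl trifluoromethanesulfonate CC(C)(C)[Si](C)(C)OS(=O)(=O)C(F)(F)F
Why: Silylation of a hindered secondary alcohol with the silyl triflate; a silyl ether at C8 (a poor leaving group) is needed later next to the alkenylchromium centre.

Step 6
Reactants: 9 (4R)-4-benzyl-3-[(2R,4R)-2-(TBS-oxy)-4-methylhex-5-enoyl]oxazolidin-2-one
Product: 10 (2R,4R)-2-(TBS-oxy)-N-methoxy-N,4-dimethylhex-5-enamide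
Conditions: MeONHMe·HCl, AlMe3, CH2Cl2, 0 °C → rt
Reagents that add atoms: N,O-dimethylhydroxylamine hydrochloride CNOC.Cl
Why: Aluminium amide transamidation cleaves the exocyclic acyl–N bond to give the Weinreb amide and returns the auxiliary; the α-silyloxy stereocenter is not enolised under these conditions.

Step 7
Reactants: 10 (2R,4R)-2-(TBS-oxy)-N-methoxy-N,4-dimethylhex-5-enamide; 11 methyl 3-[(4-methoxybenzyl)oxy]propanoate
Product: 13 methyl (4R,6R)-4-(TBS-oxy)-2-(PMB-oxymethyl)-6-methyl-3-oxooct-7-enoate, via lithium enolate 12 (not isolated)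
Conditions: 11, LDA, THF, −78 °C; then 10, −78 → −40 °C; aq. NH4Cl
Reagents that add atoms: none
Why: Claisen-type acylation of an ester enolate by a Weinreb amide; the chelated tetrahedral adduct collapses only on work-up, so no second addition occurs, and at low temperature the β-alkoxy enolate should not eliminate.

Step 8
Reactants: 13 methyl (4R,6R)-4-(TBS-oxy)-2-(PMB-oxymethyl)-6-methyl-3-oxooct-7-enoate
Product: 15 methyl (2Z,4R,6R)-4-(TBS-oxy)-2-(PMB-oxymethyl)-6-methyl-3-(triflyloxy)octa-2,7-dienoate, via sodium enolate 14 (not isolated)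
Conditions: NaH, THF, 0 °C; then PhNTf2, 0 °C
Reagents that add atoms: N-phenylbis(trifluoromethanesulfonimide) O=S(=O)(N(c1ccccc1)S(=O)(=O)C(F)(F)F)C(F)(F)F
Why: O-Sulfonylation of the sodium-chelated (Z)-enolate of the β-keto ester should give the enol triflate with OTf cis to the ester, that is C8 cis to C13, which is the geometry the butenolide needs.

Step 9
Reactants: 16 ethyl (2E)-3-methyl-4-oxobut-2-enoate
Product: 17 ethyl (2E)-4-hydroxy-3-methylbut-2-enoate
Conditions: NaBH4, CeCl3·7H2O, MeOH, −20 °C
Reagents that add atoms: none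
Why: Luche reduction; 1,2-reduction of the aldehyde in the presence of the conjugated ester, with the E alkene retained.

Step 10
Reactants: 17 ethyl (2E)-4-hydroxy-3-methylbut-2-enoate
Product: 18 ethyl (2E)-4-(TBS-oxy)-3-methylbut-2-enoate
Conditions: TBSCl, imidazole, DMF, rt
Reagents that add atoms: tert-butyldimethylsilyl chloride CC(C)(C)[Si](C)(C)Cl
Why: Imidazole-mediated silylation of a primary alcohol.

Step 11
Reactants: 18 ethyl (2E)-4-(TBS-oxy)-3-methylbut-2-enoate
Product: 19 (2E)-4-(TBS-oxy)-3-methylbut-2-en-1-ol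
Conditions: DIBAL-H, CH2Cl2, −78 °C; Rochelle salt
Reagents that add atoms: none
Why: DIBAL-H reduces the conjugated ester to the allylic alcohol without touching the silyl ether or the alkene geometry.

Step 12
Reactants: 19 (2E)-4-(TBS-oxy)-3-methylbut-2-en-1-ol
Product: 20 [(2R,3R)-3-(TBS-oxymethyl)-3-methyloxiran-2-yl]methanol
Conditions: Ti(OiPr)4 (cat.), D-(−)-diethyl tartrate (cat.), t-BuOOH, 4 Å MS, CH2Cl2, −20 °C
Reagents that add atoms: tert-butyl hydroperoxide CC(C)(C)OO
Why: Sharpless asymmetric epoxidation of a 3,3-disubstituted (E)-allylic alcohol; with D-(−)-tartrate the oxygen should be delivered to the face that gives the (2R,3R)-epoxy alcohol, which sets C4 and C5 together.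

Step 13
Reactants: 20 [(2R,3R)-3-(TBS-oxymethyl)-3-methyloxiran-2-yl]methanol
Product: 21 (2S,3R)-3-(TBS-oxymethyl)-3-methyloxirane-2-carbaldehyde
Conditions: Dess–Martin periodinane, NaHCO3, CH2Cl2, 0 °C → rt
Reagents that add atoms: none
Why: Buffered Dess–Martin oxidation should give the epoxy aldehyde (C6) without epimerisation at C5 or opening of the epoxide.

Step 14
Reactants: 15 methyl (2Z,4R,6R)-4-(TBS-oxy)-2-(PMB-oxymethyl)-6-methyl-3-(triflyloxy)octa-2,7-dienoate; 21 (2S,3R)-3-(TBS-oxymethyl)-3-methyloxirane-2-carbaldehyde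
Product: 23 (5R)-4-[(1R,3R)-1-(TBS-oxy)-3-methylpent-4-en-1-yl]-5-[(2R,3R)-3-(TBS-oxymethyl)-3-methyloxiran-2-yl]-3-(PMB-oxymethyl)furan-2(5H)-one, via hydroxy ester 22 (not isolated)
Conditions: CrCl2, NiCl2 (cat.), DMF, rt; aq. NH4Cl work-up
Reagents that add atoms: none
Why: Nozaki–Hiyama–Kishi coupling; zerovalent nickel inserts into the C–OTf bond, the alkenyl group passes to trivalent chromium with retention of geometry and adds to the aldehyde. Felkin–Anh addition anti to the epoxide C–O bond should give the erythro (6R) alkoxide, which is cis to the ester and lactonises to the butenolide.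

Step 15
Reactants: 23 bis-TBS butenolide (see step 14)
Product: 24 (5R)-4-[(1R,3R)-1-hydroxy-3-methylpent-4-en-1-yl]-5-[(2R,3R)-3-(hydroxymethyl)-3-methyloxiran-2-yl]-3-(PMB-oxymethyl)furan-2(5H)-one
Conditions: HF·pyridine, pyridine, THF, 0 °C → rt
Reagents that add atoms: none
Why: Fluoride-mediated cleavage of both silyl ethers; buffering with pyridine should keep the trisubstituted epoxide intact.

Step 16
Reactants: 24 diol (see step 15)
Product: 25 (2S,3R)-3-[(2R)-3-[(1R,3R)-1-hydroxy-3-methylpent-4-en-1-yl]-4-(PMB-oxymethyl)-5-oxo-2,5-dihydrofuran-2-yl]-2-methyloxirane-2-carbaldehyde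
Conditions: TEMPO (cat.), PhI(OAc)2, CH2Cl2, rt
Reagents that add atoms: none
Why: Oxoammonium (TEMPO) oxidation is selective for the primary alcohol over the hindered secondary allylic C8 alcohol; C4 is quaternary, so the new aldehyde (C3) cannot epimerise.

Step 17
Reactants: 25 epoxy aldehyde (see step 16)
Product: 26 aldoxime of 25 (C3H=NOH)
Conditions: NH2OH·HCl, pyridine, EtOH, 0 °C
Reagents that add atoms: hydroxylamine hydrochloride NO.Cl
Why: Condensation of the aldehyde with hydroxylamine; both oxime isomers lead to the same nitrile oxide.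

Step 18
Reactants: 26 aldoxime (C3H=NOH, C1=C2 vinyl, free 8-OH, 13-OPMB)
Product: 29 isoxazoline-bridged macrocyclic alcohol (C3=N–O–C1, ring bond C2–C3), via hydroximoyl chloride 27 (not isolated), via nitrile oxide 28 (not isolated)
Conditions: NCS, DMF, 0 °C → rt; then slow addition to KHCO3, EtOAc (high dilution), 40 °C
Reagents that add atoms: none
Why: Intramolecular nitrile oxide–alkene cycloaddition (Huisgen (3+2) cycloaddition): NCS chlorinates the aldoxime to hydroximoyl chloride 27, bicarbonate removes HCl to give nitrile oxide 28, and the dipole adds in a concerted, asynchronous way across C1=C2. The closest known reaction type is the macrocyclising nitrile oxide cycloaddition used as an aldol surrogate for rings of ten and more members. Two rings close at once: the ten-membered carbocycle by C3–C2 bond formation in the bridged mode, in which dipole and alkene are joined end to end, and the isoxazoline by the accompanying O–C1 bond. Regioselectivity (dipole carbon to the unsubstituted terminus C2, oxygen to C1) follows the normal frontier-orbital and steric preference for monosubstituted alkenes, and the fused alternative would need the disfavoured orientation as well as a nine-membered ring. The selectivity that matters is ring closure over dimerisation to the furoxan: the nitrile oxide carbon sits on the fully substituted C4, which slows dimerisation, and slow generation at high dilution keeps the dipole concentration low. The only reactive dipolarophile is the vinyl group, because the butenolide alkene is tetrasubstituted and electron-poor. The new center C1 is set by the ring conformation but is removed in step 27, so its configuration does not matter, and C4, C5, C6, C8 and C10 are not touched. No strong base is present, so the C6 proton, the epoxide and the free C8 hydroxyl should survive, and the butenolide and the trans-epoxide act as turn elements that bring the chain ends together.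

Step 19
Reactants: 30 tert-butyldimethyl(prop-2-yn-1-yloxy)silane
Product: 32 tert-butyl 4-(TBS-oxy)but-2-ynoate, via lithium acetylide 31 (not isolated)
Conditions: n-BuLi, THF, −78 °C; then Boc2O, −78 → 0 °C
Reagents that add atoms: di-tert-butyl dicarbonate CC(C)(C)OC(=O)OC(=O)OC(C)(C)C
Why: Deprotonation of the terminal alkyne and C-acylation of the acetylide gives the tert-butyl ynoate.

Step 20
Reactants: 32 tert-butyl 4-(TBS-oxy)but-2-ynoate
Product: 34 tert-butyl (2Z)-4-(TBS-oxy)-3-methylbut-2-enoate, via alkenylcuprate 33 (not isolated)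
Conditions: Me2CuLi (MeLi, CuI), THF, −78 °C; MeOH, −78 °C
Reagents that add atoms: lithium dimethylcuprate (made in the flask from MeLi and CuI) [Li+].C[Cu-]C
Why: Syn-carbocupration (conjugate addition) of the ynoate and protonation of the alkenylcuprate with retention at −78 °C places methyl and hydrogen cis, which gives the Z enoate.

Step 21
Reactants: 34 tert-butyl (2Z)-4-(TBS-oxy)-3-methylbut-2-enoate
Product: 36 tert-butyl (2Z)-4-acetoxy-3-methylbut-2-enoate, via hydroxy ester 35 (not isolated)
Conditions: HF·pyridine, THF, 0 °C; then pyridine, Ac2O, DMAP (cat.), 0 °C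
Reagents that add atoms: acetic anhydride CC(=O)OC(C)=O
Why: Desilylation followed at once by acetylation in the same flask; the bulky tert-butyl ester slows lactonisation of the transient (Z)-γ-hydroxy enoate.

Step 22
Reactants: 36 tert-butyl (2Z)-4-acetoxy-3-methylbut-2-enoate
Product: 37 (2Z)-4-acetoxy-3-methylbut-2-enoic acid
Conditions: TFA, CH2Cl2, 0 °C → rt
Reagents that add atoms: none
Why: Acidolysis of the tert-butyl ester with loss of isobutene; the primary acetate and the Z alkene are unchanged.

Step 23
Reactants: 29 isoxazoline-bridged macrocyclic alcohol; 37 (2Z)-4-acetoxy-3-methylbut-2-enoic acid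
Product: 38 8-O-[(2Z)-4-acetoxy-3-methylbut-2-enoyl] ester of 29
Conditions: EDC·HCl, DMAP, CH2Cl2, 0 °C → rt
Reagents that add atoms: none
Why: Steglich esterification of the single free (C8) hydroxyl; the isoxazoline and the epoxide are inert to carbodiimide and DMAP, and no enolisable β-diketone is present yet.

Step 24
Reactants: 38 C8 ester with 13-OPMB
Product: 39 C13 alcohol (PMB removed)
Conditions: DDQ, CH2Cl2/pH 7 buffer, 0 °C → rt
Reagents that add atoms: none
Why: Oxidative PMB cleavage (hydride abstraction by DDQ, hydrolysis of the oxocarbenium ion) under neutral conditions.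

Step 25
Reactants: 39 C13 alcohol
Product: 40 C13 acetate (isoxazoline form of the target)
Conditions: Ac2O, pyridine, CH2Cl2, 0 °C
Reagents that add atoms: acetic anhydride CC(=O)OC(C)=O
Why: Acetylation of the only free (primary allylic) hydroxyl.

Step 26
Reactants: 40 C13 acetate (isoxazoline)
Product: 42 β-hydroxy ketone (C1–OH, C3=O), via hydroxy imine 41 (not isolated)
Conditions: Mo(CO)6, MeCN/H2O, 80 °C
Reagents that add atoms: water O
Why: Reductive N–O cleavage of the isoxazoline by zerovalent molybdenum gives the β-hydroxy imine, which is hydrolysed in the aqueous medium to the β-hydroxy ketone; the medium is neutral, so the epoxy ketone, the esters and C10 should survive.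

Step 27
Reactants: 42 β-hydroxy ketone
Product: 43 target CNP0274470.1
Conditions: Dess–Martin periodinane, NaHCO3, CH2Cl2, 0 °C → rt
Reagents that add atoms: none
Why: Dess–Martin oxidation of a β-hydroxy ketone to the β-diketone under buffered conditions without base; C10 already has its final configuration.

## Compound list

1 | (3R)-3,7-dimethylocta-1,6-diene [(R)-β-citronellene] | C=C[C@H](C)CCC=C(C)C | starting material
2 | 3,3-dimethyl-5-[(3R)-3-methylpent-4-en-1-yl]-1,2,4-trioxolane (ozonide) | C=C[C@H](C)CCC1OOC(C)(C)O1 | intermediate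
3 | (4R)-4-methylhex-5-enal | C=C[C@H](C)CCC=O | intermediate
4 | (4R)-4-methylhex-5-enoic acid | C=C[C@H](C)CCC(=O)O | intermediate
5 | (4R)-4-benzyloxazolidin-2-one | O=C1OC[C@@H](Cc2ccccc2)N1 | starting material
6 | (4R)-4-benzyl-3-[(4R)-4-methylhex-5-enoyl]oxazolidin-2-one | C=C[C@H](C)CCC(=O)N1C(=O)OC[C@H]1Cc1ccccc1 | intermediate
7 | sodium (Z)-enolate of 6 | C=C[C@H](C)C/C=C(\[O-])N1C(=O)OC[C@H]1Cc1ccccc1.[Na+] | intermediate
8 | (4R)-4-benzyl-3-[(2R,4R)-2-hydroxy-4-methylhex-5-enoyl]oxazolidin-2-one | C=C[C@H](C)C[C@@H](O)C(=O)N1C(=O)OC[C@H]1Cc1ccccc1 | intermediate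
9 | (4R)-4-benzyl-3-[(2R,4R)-2-[(tert-butyldimethylsilyl)oxy]-4-methylhex-5-enoyl]oxazolidin-2-one | C=C[C@H](C)C[C@@H](O[Si](C)(C)C(C)(C)C)C(=O)N1C(=O)OC[C@H]1Cc1ccccc1 | intermediate
10 | (2R,4R)-2-[(tert-butyldimethylsilyl)oxy]-N-methoxy-N,4-dimethylhex-5-enamide | C=C[C@H](C)C[C@@H](O[Si](C)(C)C(C)(C)C)C(=O)N(C)OC | intermediate
11 | methyl 3-[(4-methoxybenzyl)oxy]propanoate | COC(=O)CCOCc1ccc(OC)cc1 | starting material
12 | lithium enolate of 11 | [Li+].[O-]C(OC)=CCOCc1ccc(OC)cc1 | intermediate
13 | methyl (4R,6R)-4-[(tert-butyldimethylsilyl)oxy]-2-{[(4-methoxybenzyl)oxy]methyl}-6-methyl-3-oxooct-7-enoate (both C2 epimers; C2 = C11) | C=C[C@H](C)C[C@@H](O[Si](C)(C)C(C)(C)C)C(=O)C(COCc1ccc(OC)cc1)C(=O)OC | intermediate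
14 | sodium (Z)-enolate of 13 | C=C[C@H](C)C[C@@H](O[Si](C)(C)C(C)(C)C)/C([O-])=C(\COCc1ccc(OC)cc1)C(=O)OC.[Na+] | intermediate
15 | methyl (2Z,4R,6R)-4-[(tert-butyldimethylsilyl)oxy]-2-{[(4-methoxybenzyl)oxy]methyl}-6-methyl-3-{[(trifluoromethyl)sulfonyl]oxy}octa-2,7-dienoate | C=C[C@H](C)C[C@@H](O[Si](C)(C)C(C)(C)C)/C(OS(=O)(=O)C(F)(F)F)=C(\COCc1ccc(OC)cc1)C(=O)OC | intermediate
16 | ethyl (2E)-3-methyl-4-oxobut-2-enoate | CCOC(=O)/C=C(\C)C=O | starting material
17 | ethyl (2E)-4-hydroxy-3-methylbut-2-enoate | CCOC(=O)/C=C(\C)CO | intermediate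
18 | ethyl (2E)-4-[(tert-butyldimethylsilyl)oxy]-3-methylbut-2-enoate | CCOC(=O)/C=C(\C)CO[Si](C)(C)C(C)(C)C | intermediate
19 | (2E)-4-[(tert-butyldimethylsilyl)oxy]-3-methylbut-2-en-1-ol | OC/C=C(\C)CO[Si](C)(C)C(C)(C)C | intermediate
20 | [(2R,3R)-3-{[(tert-butyldimethylsilyl)oxy]methyl}-3-methyloxiran-2-yl]methanol | OC[C@H]1O[C@]1(C)CO[Si](C)(C)C(C)(C)C | intermediate
21 | (2S,3R)-3-{[(tert-butyldimethylsilyl)oxy]methyl}-3-methyloxirane-2-carbaldehyde | O=C[C@H]1O[C@]1(C)CO[Si](C)(C)C(C)(C)C | intermediate
22 | open-chain hydroxy ester from addition of C7 of 15 to the aldehyde of 21 (C6 carbinol R, C6 cis to the methyl ester, C8 cis to C13) | COC(=O)/C(COCc1ccc(OC)cc1)=C(\[C@@H](O)[C@H]1O[C@]1(C)CO[Si](C)(C)C(C)(C)C)[C@H](O[Si](C)(C)C(C)(C)C)C[C@@H](C)C=C | intermediate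
23 | (5R)-4-[(1R,3R)-1-[(tert-butyldimethylsilyl)oxy]-3-methylpent-4-en-1-yl]-5-[(2R,3R)-3-{[(tert-butyldimethylsilyl)oxy]methyl}-3-methyloxiran-2-yl]-3-{[(4-methoxybenzyl)oxy]methyl}furan-2(5H)-one | O=C1O[C@@H]([C@H]2O[C@]2(C)CO[Si](C)(C)C(C)(C)C)C([C@H](O[Si](C)(C)C(C)(C)C)C[C@@H](C)C=C)=C1COCc1ccc(OC)cc1 | intermediate
24 | (5R)-4-[(1R,3R)-1-hydroxy-3-methylpent-4-en-1-yl]-5-[(2R,3R)-3-(hydroxymethyl)-3-methyloxiran-2-yl]-3-{[(4-methoxybenzyl)oxy]methyl}furan-2(5H)-one | O=C1O[C@@H]([C@H]2O[C@]2(C)CO)C([C@H](O)C[C@@H](C)C=C)=C1COCc1ccc(OC)cc1 | intermediate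
25 | (2S,3R)-3-[(2R)-3-[(1R,3R)-1-hydroxy-3-methylpent-4-en-1-yl]-4-{[(4-methoxybenzyl)oxy]methyl}-5-oxo-2,5-dihydrofuran-2-yl]-2-methyloxirane-2-carbaldehyde | O=C1O[C@@H]([C@H]2O[C@]2(C)C=O)C([C@H](O)C[C@@H](C)C=C)=C1COCc1ccc(OC)cc1 | intermediate
26 | oxime of 25: (2R,3R)-3-[(2R)-3-[(1R,3R)-1-hydroxy-3-methylpent-4-en-1-yl]-4-{[(4-methoxybenzyl)oxy]methyl}-5-oxo-2,5-dihydrofuran-2-yl]-2-methyloxirane-2-carbaldehyde oxime | O=C1O[C@@H]([C@H]2O[C@]2(C)C=NO)C([C@H](O)C[C@@H](C)C=C)=C1COCc1ccc(OC)cc1 | intermediate
27 | hydroximoyl chloride of 26 (C3(Cl)=NOH; N-hydroxy oxirane-2-carboximidoyl chloride) | O=C1O[C@@H]([C@H]2O[C@]2(C)C(Cl)=NO)C([C@H](O)C[C@@H](C)C=C)=C1COCc1ccc(OC)cc1 | intermediate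
28 | nitrile oxide from 27 (C3≡N–O on quaternary C4) | O=C1O[C@@H]([C@H]2O[C@]2(C)C#[N+][O-])C([C@H](O)C[C@@H](C)C=C)=C1COCc1ccc(OC)cc1 | intermediate
29 | macrocyclic isoxazoline alcohol: ten-membered carbocycle C1–C10 of 43 in which C3=N–O–C1 forms a 4,5-dihydroisoxazole (C2 is its CH2); 4,5-epoxide, 12,6-butenolide and C4, C5, C6, C8, C10 arranged as in 43; 8-OH free, 13-O-(4-methoxybenzyl); C1 not defined | COc1ccc(COCC2=C3[C@@H](OC2=O)[C@H]4O[C@]4(C)C5=NOC(C5)[C@H](C)C[C@H]3O)cc1 | intermediate
30 | tert-butyldimethyl(prop-2-yn-1-yloxy)silane | C#CCO[Si](C)(C)C(C)(C)C | starting material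
31 | lithium acetylide of 30 | [Li]C#CCO[Si](C)(C)C(C)(C)C | intermediate
32 | tert-butyl 4-[(tert-butyldimethylsilyl)oxy]but-2-ynoate | CC(C)(C)OC(=O)C#CCO[Si](C)(C)C(C)(C)C | intermediate
33 | lithium alkenyl(methyl)cuprate from syn-addition of Me2CuLi to 32 (Cu on C2, cis to the new methyl) | CC(C)(C)OC(=O)/C([Cu-]C)=C(/C)CO[Si](C)(C)C(C)(C)C.[Li+] | intermediate
34 | tert-butyl (2Z)-4-[(tert-butyldimethylsilyl)oxy]-3-methylbut-2-enoate | CC(C)(C)OC(=O)/C=C(/C)CO[Si](C)(C)C(C)(C)C | intermediate
35 | tert-butyl (2Z)-4-hydroxy-3-methylbut-2-enoate | CC(C)(C)OC(=O)/C=C(/C)CO | intermediate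
36 | tert-butyl (2Z)-4-acetoxy-3-methylbut-2-enoate | CC(C)(C)OC(=O)/C=C(/C)COC(C)=O | intermediate
37 | (2Z)-4-acetoxy-3-methylbut-2-enoic acid | OC(=O)/C=C(/C)COC(C)=O | intermediate
38 | 29 esterified at O8 with the (2Z)-4-acetoxy-3-methylbut-2-enoyl group (13-OPMB retained) | COc1ccc(COCC2=C3[C@@H](OC2=O)[C@H]4O[C@]4(C)C5=NOC(C5)[C@H](C)C[C@H]3OC(=O)/C=C(/C)COC(C)=O)cc1 | intermediate
39 | 38 with free C13 hydroxyl | OCC1=C2[C@@H](OC1=O)[C@H]3O[C@]3(C)C4=NOC(C4)[C@H](C)C[C@H]2OC(=O)/C=C(/C)COC(C)=O | intermediate
40 | 13-acetate of 39 (target with C1–O–N=C3 isoxazoline in place of the two ketones) | CC(=O)OCC1=C2[C@@H](OC1=O)[C@H]3O[C@]3(C)C4=NOC(C4)[C@H](C)C[C@H]2OC(=O)/C=C(/C)COC(C)=O | intermediate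
41 | 1-hydroxy-3-imino compound from N–O cleavage of 40 | CC(=O)OCC1=C2[C@@H](OC1=O)[C@H]3O[C@]3(C)C(=N)CC(O)[C@H](C)C[C@H]2OC(=O)/C=C(/C)COC(C)=O | intermediate
42 | 1-hydroxy-3-oxo compound (β-hydroxy ketone; C1 not defined) | CC(=O)OCC1=C2[C@@H](OC1=O)[C@H]3O[C@]3(C)C(=O)CC(O)[C@H](C)C[C@H]2OC(=O)/C=C(/C)COC(C)=O | intermediate
43 | CNP0274470.1: (4S,5R,6R,8R,10R)-13-acetoxy-8-[(2Z)-4-acetoxy-3-methylbut-2-enoyloxy]-4,5-epoxy-1,3-dioxogermacr-7(11)-en-12,6-olide | CC(=O)OCC1=C2[C@@H](OC1=O)[C@H]1O[C@]1(C)C(=O)CC(=O)[C@H](C)C[C@H]2OC(=O)/C=C(/C)COC(C)=O | target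

## Step count and risks

Total step count: 27 (steps 1–8 give fragment 15, steps 9–13 fragment 21, steps 19–22 acid 37, steps 14–18 and 23–27 the union and end-game). Longest linear sequence: 18 steps (1–8, 14–18, 23–27).

Least certain steps:

Step 18 (key step). Dimerisation of the nitrile oxide to a furoxan, or oligomerisation, may outrun the entropically costly ten-membered closure, or the ring may close in the fused mode. Fallback (aldol ring closure in place of the cycloaddition): starting from 25, esterification with 37 (EDC·HCl, DMAP) gives the C8 ester F1. Wacker oxidation of its vinyl group (PdCl2, CuCl, O2, DMF/H2O) gives the methyl ketone F2. A boron-mediated intramolecular aldol addition ((c-Hex)2BCl, Et3N, high dilution) of the C2 enolate to the C3 aldehyde gives the macrocyclic 3-hydroxy-1-ketone F3. DDQ gives the C13 alcohol F4, and acetylation (Ac2O, pyridine; the C3 carbinol next to quaternary C4 is too hindered to react) gives the acetate F5. Dess–Martin oxidation of F5 gives 43, where the fallback rejoins the route.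

Step 14. Addition of the hindered tetrasubstituted alkenylchromium may be slow. Facial selectivity may be lost if trivalent chromium chelates the epoxide oxygen, since chelate control favours the C6 epimer. Divalent chromium may open the epoxy aldehyde reductively. Fallback (acylation, then chelation-controlled reduction): from 15, Pd(PPh3)4, Me3SnSnMe3 and LiCl give the alkenylstannane F6. From 20, TEMPO/PhI(OAc)2 in aqueous MeCN gives the epoxy acid F7, and EDC·HCl/EtSH gives the thioester F8. A Liebeskind–Srogl-type coupling of F6 with F8 (Pd2(dba)3, tri(2-furyl)phosphine, CuO2PPh2) gives the ketone F9. Zn(BH4)2 reduces F9 through the zinc chelate of the ketone and epoxide oxygens to the erythro alcohol 22, which lactonises to 23, where the route is rejoined.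

Step 26. Zerovalent molybdenum may add oxidatively to the allylic acetate on C13 or deoxygenate the epoxide, and the β-hydroxy ketone may undergo retro-aldol cleavage at 80 °C. Fallback (change of order, so that no acetate sits on the butenolide during N–O cleavage): from 39 the N–O bond is cleaved (Raney nickel, H2, B(OH)3, aqueous MeOH) to the diol F10. Its primary C13 hydroxyl is then acetylated selectively (AcCl, 2,4,6-collidine, −78 °C) in the presence of the secondary C1 carbinol, which returns to 42.

## Further compounds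

F1 | step 18 | C8 (2Z)-4-acetoxy-3-methylbut-2-enoate of aldehyde 25 | O=C1O[C@@H]([C@H]2O[C@]2(C)C=O)C([C@H](OC(=O)/C=C(/C)COC(C)=O)C[C@@H](C)C=C)=C1COCc1ccc(OC)cc1
F2 | step 18 | methyl ketone from Wacker oxidation of F1 (C1 acetyl, C3 aldehyde) | O=C1O[C@@H]([C@H]2O[C@]2(C)C=O)C([C@H](OC(=O)/C=C(/C)COC(C)=O)C[C@@H](C)C(C)=O)=C1COCc1ccc(OC)cc1
F3 | step 18 | macrocyclic aldol product (C3–OH, C1=O, 13-OPMB, C8 ester; C3 not defined) | COc1ccc(COCC2=C3[C@@H](OC2=O)[C@H]4O[C@]4(C)C(O)CC(=O)[C@H](C)C[C@H]3OC(=O)/C=C(/C)COC(C)=O)cc1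
F4 | step 18 | C13 alcohol from F3 | OCC1=C2[C@@H](OC1=O)[C@H]3O[C@]3(C)C(O)CC(=O)[C@H](C)C[C@H]2OC(=O)/C=C(/C)COC(C)=O
F5 | step 18 | C13 acetate of F4 (3-hydroxy-1-oxo isomer of 42) | CC(=O)OCC1=C2[C@@H](OC1=O)[C@H]3O[C@]3(C)C(O)CC(=O)[C@H](C)C[C@H]2OC(=O)/C=C(/C)COC(C)=O
F6 | step 14 | methyl (2Z,4R,6R)-4-[(tert-butyldimethylsilyl)oxy]-2-{[(4-methoxybenzyl)oxy]methyl}-6-methyl-3-(trimethylstannyl)octa-2,7-dienoate | C=C[C@H](C)C[C@@H](O[Si](C)(C)C(C)(C)C)/C([Sn](C)(C)C)=C(\COCc1ccc(OC)cc1)C(=O)OC
F7 | step 14 | (2S,3R)-3-{[(tert-butyldimethylsilyl)oxy]methyl}-3-methyloxirane-2-carboxylic acid | OC(=O)[C@H]1O[C@]1(C)CO[Si](C)(C)C(C)(C)C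
F8 | step 14 | S-ethyl (2S,3R)-3-{[(tert-butyldimethylsilyl)oxy]methyl}-3-methyloxirane-2-carbothioate | CCSC(=O)[C@H]1O[C@]1(C)CO[Si](C)(C)C(C)(C)C
F9 | step 14 | C6 ketone corresponding to 22 (epoxy ketone cis to the methyl ester) | COC(=O)/C(COCc1ccc(OC)cc1)=C(\C(=O)[C@H]1O[C@]1(C)CO[Si](C)(C)C(C)(C)C)[C@H](O[Si](C)(C)C(C)(C)C)C[C@@H](C)C=C
F10 | step 26 | 1,13-diol: β-hydroxy ketone from N–O cleavage of 39 | OCC1=C2[C@@H](OC1=O)[C@H]3O[C@]3(C)C(=O)CC(O)[C@H](C)C[C@H]2OC(=O)/C=C(/C)COC(C)=O
A1 | alternative 1 | keto aldehyde: butenolide with C3 epoxy aldehyde, C1 methyl ketone, 8-OTBS, 13-OPMB | O=C1O[C@@H]([C@H]2O[C@]2(C)C=O)C([C@H](O[Si](C)(C)C(C)(C)C)C[C@@H](C)C(C)=O)=C1COCc1ccc(OC)cc1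
A2 | alternative 1 | macrocyclic β-hydroxy ketone (C3–OH, C1=O, 8-OTBS, 13-OPMB) | COc1ccc(COCC2=C3[C@@H](OC2=O)[C@H]4O[C@]4(C)C(O)CC(=O)[C@H](C)C[C@H]3O[Si](C)(C)C(C)(C)C)cc1
A3 | alternative 2 | aldehyde–triflate: 4-triflyloxybutenolide joined through the epoxide to an isoxazoline that carries the C10–C9–C8 aldehyde chain | O=C1O[C@@H]([C@H]2O[C@]2(C)C2=NOC(C2)[C@H](C)CC=O)C(OS(=O)(=O)C(F)(F)F)=C1COCc1ccc(OC)cc1
A4 | alternative 2 | macrocyclic allylic alcohol as a mixture of C8 epimers | COc1ccc(COCC2=C3[C@@H](OC2=O)[C@H]4O[C@]4(C)C5=NOC(C5)[C@H](C)CC3O)cc1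
A5 | alternative 3 | cyclohexanone with quaternary C6 (butenolide γ-carbon) bearing the (Z)-enone side chain C5=C4(Me)–C3(=O)–C2H3 | CC(=O)/C(C)=C\C12OC(=O)C(COCc3ccc(OC)cc3)=C1[C@H](O[Si](C)(C)C(C)(C)C)C[C@@H](C)C2=O
A6 | alternative 3 | ten-membered 1,3-diketone with (Z)-4,5-alkene (C6 not defined) | C[C@@H]1C[C@@H](O[Si](C)(C)C(C)(C)C)C2=C(COCc3ccc(OC)cc3)C(=O)OC2/C=C(C)\C(=O)CC1=O
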